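Compound numbers used below are those of the steps and of the compound list.

## Analysis of the target

The target 26 is a 2,3-trans-3,4-trans 4-arylflavan-3-ol. Its chroman core (O1, C2, C3, C4, C4a, C8a) is fused to the phenolic ring A (hydroxyl on C7). C2 carries the 4-hydroxyphenyl ring B, C3 a secondary hydroxyl, and C4 the resorcinol ring D. Ring D is bonded to C4 through D1, has hydroxyls on D2 and D4, and on D6 an (E)-ethenyl bridge to the catechol ring E.

The three stereocentres are contiguous and (2R,3S,4S): ring B and ring D are cis to each other and both are trans to the C3 hydroxyl. Seven free hydroxyls, a catechol and an electron-rich stilbene make the compound sensitive to air, light and acid. The C2–O1 bond is a para-oxygenated benzylic ether and C4–H is doubly benzylic, so strong acid can ionise or epimerise both, and the stilbene forbids hydrogenolysis at the end.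

The difficulty lies in three things: a C4 centre that bears the di-ortho-substituted, very electron-rich ring D, three adjacent stereocentres, and seven oxygens that must be told apart. The feature that is used is the position of O1 on ring A. O1 sits on C8a, ortho to the C4 branch on C4a and meta to the C7 hydroxyl, which is para to C4a. Ring A is therefore a para-alkylphenol in disguise; once that phenol is oxidised to a cyclohexa-2,5-dienone, C8a is a β-carbon within reach of an oxygen on C2.

## Retrosynthetic reasoning

**Deprotection (26 from 25).** The last operation removes six benzyl groups from 25 and cuts no skeletal bond. It fixes two rules for everything before it: all steps must tolerate benzyl ethers, and the final cleavage must use a Lewis acid with a cation trap, because a hydrogenolytic cleavage would saturate the stilbene. The C7 oxygen is already free in 25 because it is the phenol through which ring A is dearomatised.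

**O1–C8a (25 from 22, through 23 and 24).** The pyran ring is opened at the aryl ether bond O1–C8a. This is the one ring bond that touches no stereocentre, so C2, C3 and C4 can be built in an open chain and carried through the closure unchanged. Cutting O1–C2 would need a 1,3-dioxygenated ring A and a benzylic cation or leaving group at C2, which puts that centre at risk. Cutting a C–C bond of the ring would make the closure responsible for stereochemistry. What is gained is that ring A becomes a plain para-substituted phenol, and that two centres which are both nucleophilic by nature (the C2 oxygen and the arene carbon C8a) can be joined after the arene has been made electrophilic. In the forward direction 22 must lose its silyl group to give 23, the C2 hydroxyl must add to C8a to give 24, and the methoxy group on C4a must then leave so that ring A is aromatic again.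

**Ring A oxidation level (22 from 21, 21 from 20).** Dienone 22 comes from phenol 21 by a two-electron oxidation in an alcohol solvent that supplies the C4a methoxy group. No skeletal bond is cut, but the protecting-group pattern is decided here. The C2 oxygen must be capped during the oxidation, or it would close a five-membered spiro ether onto C4a. The C3 oxygen must stay capped in the ring closure, or it would close a five-membered ring onto C8a. The ring A oxygen must be the only phenol that is freed, hence an allyl ether in 20 against benzyl ethers elsewhere.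

**C2–ring B (20 from 19, 19 from 18, 18 from 17, 17 from 14 and 16).** The bond between C2 and ring B is cut, which leads to aldehyde 14 and the aryl Grignard reagent 16 made from 15. The C2 and C3 oxygens are anti in the open chain (this is what becomes 2,3-trans). Addition of an aryl metal to the α-benzyloxy aldehyde 14 cannot be trusted to give that relation, because chelation leads to the syn isomer. The mixture 17 is therefore oxidised to ketone 18, and the centre is set by chelation-controlled hydride delivery, which gives the anti alcohol 19.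

**Oxygen differentiation (14 from 13, 13 from 12, 12 from 11).** Aldehyde 14 is traced to diol 11 without cutting a skeletal bond. A benzylidene acetal (12) and its reductive opening place the benzyl group on the hindered C3 oxygen and leave the primary alcohol of 13 free for oxidation. This takes two operations where a protect, benzylate, deprotect sequence takes three.

**C4–C4a (11 from 8 and 10).** The bond between C4 and ring A is cut, which leads to the benzylic epoxide 8 and the aryl Grignard reagent 10 made from 9. The choice of which ring sits on the epoxide is not free. A trans-epoxide opened with inversion gives the anti relation of the C3 oxygen and ring A (3,4-trans in the flavan) only if ring D is on the epoxide and ring A arrives as the nucleophile. The reverse assignment would need the cis-epoxide and a di-ortho-substituted aryl nucleophile. The forward reaction must attack the benzylic carbon, not the neighbouring one, and must do so with clean inversion.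

**Epoxide (8 from 7).** The epoxide oxygen is removed to give the (E)-allylic alcohol 7. A hydroxyl-directed asymmetric epoxidation is chosen because it leaves the stilbene double bond alone, which a dihydroxylation or a non-directed epoxidation would not. It fixes the absolute configuration of C3 directly and that of C4 by relay.

**Ring D and ring E fragment (7 from 5 and 6, 5 from 2 and 4, 2 from 1, 4 from 3).** The bond between D1 and the three-carbon chain is cut to give aryl bromide 5 and alkenylboronate 6. The stilbene double bond of 5 is cut to give aldehyde 2 and phosphonate 4. Compound 2 comes from 1 by bromination at the position that becomes D1, and 4 comes from benzylic chloride 3. The bromide is introduced on the simple aldehyde, where its regiochemistry is unambiguous, and not on the stilbene.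

## Alternatives that were turned down

**Alternative 1: ring-closing metathesis at C3=C4, then hydroboration.**
- Disconnection and key step: the C3=C4 bond is cut. A ruthenium alkylidene catalyst of the second generation would close diene A1 (vinyl on C2, 1-arylvinyl on ring A) to the 2H-chromene A2. A syn hydroboration–oxidation from the face opposite ring B would then set C3 and C4 together.
- For it: the closure is catalytic, ring A is bought with both oxygens in place, and the route to A2 is probably shorter than the route to 22. On step count up to the ring closure it is the stronger plan.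
- Against it: the only stereocentre of A1 is an ether carbon that is both allylic and para-alkoxybenzylic. It is hard to make in enantiopure form and is prone to ionise. The metathesis must engage a 1,1-disubstituted alkene that carries a di-ortho-substituted aryl group. C3 and C4 both hang on one hydroboration of a hindered, nearly flat chromene, steered only by ring B. The bromide must still be turned into the stilbene, so several steps follow the key step where the chosen route has one.
- Comparison: the chosen route sets each centre by reagent or chelate control and gives the ring closure no stereochemical task.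

**Alternative 2: ortho-quinone methide [4+2] cycloaddition with a styrylboronate.**
- Disconnection and key step: O1–C2 and C3–C4 are cut together. A chiral binaphthyl phosphoric acid would release an ortho-quinone methide from benzhydrol A3, and this would add (E)-styrylboronate A4 to give the 3-borylflavan A5 with all three centres.
- For it: it is the most convergent plan and clearly the shortest. The C–B bond would give the C3 hydroxyl with retention. On step economy and convergence it beats the chosen route.
- Against it: a single step would carry regio-, diastereo- and enantiocontrol on an untested pairing. The 2π partner is a 1,2-disubstituted styrene made less electron-rich by boron. The methide carbon is shielded by an aryl group with two ortho substituents. The 3,4-trans relation depends on the endo or exo mode and on the geometry of the quinone methide. Ring E would still have to be attached afterwards.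
- Comparison: the chosen route is longer but spreads these tasks over steps whose sense of induction is known.

**Alternative 3: cyclobutenone benzannulation that builds ring D on C4.**
- Disconnection and key step: ring D itself is cut (D2–D3, D4–D5 and D1–D2). Heating cyclobutenone A6 with silyloxyalkyne A7 would pass through a vinylketene, a [2+2] adduct and a 6π closure to the phenol A8.
- For it: the crowded, electron-rich arene is never attached to C4 as an intact ring, so no labile benzylic epoxide such as 8 is needed. On that point it is stronger than the chosen route.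
- Against it: A6 is a harder target than 22. It is a flavan that already holds all three stereocentres, with a four-membered ring on C4 and a dienyl side chain, and its vinylketene is conjugated with the styryl unit, which opens other electrocyclic paths. The differentiation of the two ring D oxygens that it offers is of no use for 26. Its step count is the highest of the four.
- Comparison: the chosen route buys ring D as an arene and pays with one delicate epoxide, for which a by-pass is described below.

Key step: step 16

Remark: 3 and 6 are taken as purchasable; if not, 3 is one step from the corresponding benzyl alcohol and 6 one step from propargyl alcohol by hydroboration with pinacolborane.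

Abbreviation in names: ArD = 2,4-bis(benzyloxy)-6-[(E)-2-[3,4-bis(benzyloxy)phenyl]ethenyl]phenyl (ring D with ring E attached).

## Route

Step 1
Reactants: 1 3,5-bis(benzyloxy)benzaldehyde
Product: 2 3,5-bis(benzyloxy)-2-bromobenzaldehyde
Conditions: NBS, MeCN, 0 °C → rt
Reagents that add atoms: N-bromosuccinimide, O=C1CCC(=O)N1Br
Why: Electrophilic aromatic bromination; C2 is ortho to one benzyloxy group and para to the other and is less crowded than C4 between the two ethers, the usual outcome for 3,5-dialkoxybenzaldehydes.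

Step 2
Reactants: 3 4-(chloromethyl)-1,2-bis(benzyloxy)benzene
Product: 4 diethyl [3,4-bis(benzyloxy)benzyl]phosphonate
Conditions: P(OEt)3 (neat), 140 °C
Reagents that add atoms: triethyl phosphite, CCOP(OCC)OCC
Why: Michaelis–Arbuzov reaction of a reactive benzylic chloride.

Step 3
Reactants: 2 3,5-bis(benzyloxy)-2-bromobenzaldehyde; 4 diethyl [3,4-bis(benzyloxy)benzyl]phosphonate
Product: 5 1,5-bis(benzyloxy)-3-[(E)-2-[3,4-bis(benzyloxy)phenyl]ethenyl]-2-bromobenzene
Conditions: KOt-Bu, THF, 0 °C → rt
Reagents that add atoms: none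
Why: Horner–Wadsworth–Emmons olefination; benzylphosphonate anions and aryl aldehydes should give the (E)-stilbene, and the aryl bromide is not touched.

Step 4
Reactants: 5 1,5-bis(benzyloxy)-3-[(E)-2-[3,4-bis(benzyloxy)phenyl]ethenyl]-2-bromobenzene; 6 (2E)-3-(4,4,5,5-tetramethyl-1,3,2-dioxaborolan-2-yl)prop-2-en-1-ol
Product: 7 (2E)-3-ArD-prop-2-en-1-ol
Conditions: Pd(OAc)2 (5 mol %), SPhos (10 mol %), K3PO4, toluene/H2O (10:1), 80 °C
Reagents that add atoms: none
Why: Suzuki–Miyaura coupling; the dialkylbiarylphosphine lets zerovalent palladium insert into the di-ortho-substituted, electron-rich aryl bromide, and the alkenyl group transfers with retention of its (E)-geometry.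

Step 5
Reactants: 7 (2E)-3-ArD-prop-2-en-1-ol
Product: 8 [(2R,3R)-3-ArD-oxiran-2-yl]methanol
Conditions: Ti(Oi-Pr)4 (10 mol %), D-(−)-diisopropyl tartrate (12 mol %), t-BuOOH, 4 Å MS, CH2Cl2, −25 °C; cold aqueous NaOH/NaCl work-up
Reagents that add atoms: tert-butyl hydroperoxide, CC(C)(C)OO
Why: Katsuki–Sharpless asymmetric epoxidation; the tetravalent titanium tartrate binds the allylic hydroxyl and delivers oxygen only to that alkene, so the stilbene is spared. The unnatural D-(−)-tartrate should give the (2R,3R)-epoxide, since the natural ester gives (2S,3S) with (E)-3-arylallylic alcohols. The acid-labile product is used at once.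

Step 6
Reactants: 8 [(2R,3R)-3-ArD-oxiran-2-yl]methanol; 9 1-bromo-4-(prop-2-en-1-yloxy)benzene
Product: 11 (2S,3S)-3-ArD-3-[4-(prop-2-en-1-yloxy)phenyl]propane-1,2-diol, via 4-(prop-2-en-1-yloxy)phenylmagnesium bromide 10 (not isolated)
Conditions: 9, Mg, THF, rt; then CuI (10 mol %), 8, THF, −40 → −15 °C
Reagents that add atoms: none
Why: Copper-catalysed opening of a 2,3-epoxy alcohol by an aryl Grignard reagent; the arylcopper species attacks the benzylic carbon anti to the C–O bond (SN2, inversion), which sets the diarylmethine centre (flavan C4) as (S), and the carbinol centre keeps its configuration from step 5. The low temperature keeps the aryl allyl ether out of copper-catalysed allylic substitution.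

Step 7
Reactants: 11 (2S,3S)-3-ArD-3-[4-(prop-2-en-1-yloxy)phenyl]propane-1,2-diol
Product: 12 (4S)-4-[(S)-ArD[4-(prop-2-en-1-yloxy)phenyl]methyl]-2-phenyl-1,3-dioxolane (both epimers at the acetal carbon)
Conditions: PhCH(OMe)2, PPTS (10 mol %), toluene, 60 °C
Reagents that add atoms: benzaldehyde dimethyl acetal, COC(OC)c1ccccc1
Why: Acid-catalysed transacetalisation to the five-membered benzylidene acetal; the new acetal centre forms as a mixture, which does not matter because it is reduced away in step 8.

Step 8
Reactants: 12 (4S)-4-[(S)-ArD[4-(prop-2-en-1-yloxy)phenyl]methyl]-2-phenyl-1,3-dioxolane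
Product: 13 (2S,3S)-2-(benzyloxy)-3-ArD-3-[4-(prop-2-en-1-yloxy)phenyl]propan-1-ol
Conditions: i-Bu2AlH (4 equiv), CH2Cl2, −78 → 0 °C; aqueous potassium sodium tartrate
Reagents that add atoms: none
Why: Reductive opening of a benzylidene acetal; the aluminium hydride binds the unhindered primary oxygen, that C–O bond breaks and hydride reduces the oxocarbenium ion. The benzyl group therefore stays on the hindered secondary oxygen (flavan C3–O) and the primary hydroxyl is freed.

Step 9
Reactants: 13 (2S,3S)-2-(benzyloxy)-3-ArD-3-[4-(prop-2-en-1-yloxy)phenyl]propan-1-ol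
Product: 14 (2S,3S)-2-(benzyloxy)-3-ArD-3-[4-(prop-2-en-1-yloxy)phenyl]propanal
Conditions: Dess–Martin periodinane, NaHCO3, CH2Cl2, 0 °C → rt
Reagents that add atoms: none
Why: Dess–Martin oxidation of a primary alcohol under buffered conditions that should not epimerise the α-benzyloxy centre; the aldehyde is used directly.

Step 10
Reactants: 14 (2S,3S)-2-(benzyloxy)-3-ArD-3-[4-(prop-2-en-1-yloxy)phenyl]propanal; 15 1-(benzyloxy)-4-bromobenzene
Product: 17 (2S,3S)-2-(benzyloxy)-1-[4-(benzyloxy)phenyl]-3-ArD-3-[4-(prop-2-en-1-yloxy)phenyl]propan-1-ol (both C1 epimers), via 4-(benzyloxy)phenylmagnesium bromide 16 (not isolated)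
Conditions: 15, Mg, THF, rt; then 14, THF, −78 °C
Reagents that add atoms: none
Why: Grignard 1,2-addition; magnesium chelation between the aldehyde and the α-benzyloxy oxygen is expected to favour the unwanted 1,2-syn epimer, so both epimers are carried on and the centre is reset in steps 11 and 12.

Step 11
Reactants: 17 (2S,3S)-2-(benzyloxy)-1-[4-(benzyloxy)phenyl]-3-ArD-3-[4-(prop-2-en-1-yloxy)phenyl]propan-1-ol
Product: 18 (2S,3S)-2-(benzyloxy)-1-[4-(benzyloxy)phenyl]-3-ArD-3-[4-(prop-2-en-1-yloxy)phenyl]propan-1-one
Conditions: Dess–Martin periodinane, NaHCO3, CH2Cl2, rt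
Reagents that add atoms: none
Why: Dess–Martin oxidation merges both carbinol epimers into one α-benzyloxy aryl ketone without touching the adjacent centres.

Step 12
Reactants: 18 (2S,3S)-2-(benzyloxy)-1-[4-(benzyloxy)phenyl]-3-ArD-3-[4-(prop-2-en-1-yloxy)phenyl]propan-1-one
Product: 19 (1R,2S,3S)-2-(benzyloxy)-1-[4-(benzyloxy)phenyl]-3-ArD-3-[4-(prop-2-en-1-yloxy)phenyl]propan-1-ol
Conditions: Zn(BH4)2, Et2O/CH2Cl2, −30 → 0 °C
Reagents that add atoms: none
Why: Chelation-controlled (Cram chelate) reduction; divalent zinc bridges the ketone and α-benzyloxy oxygens and hydride enters the five-membered chelate from the side of the α-hydrogen, away from the bulky diarylmethyl group. This should give the 1,2-anti alcohol, (1R), which is the 2,3-trans relation of the flavan.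

Step 13
Reactants: 19 (1R,2S,3S)-2-(benzyloxy)-1-[4-(benzyloxy)phenyl]-3-ArD-3-[4-(prop-2-en-1-yloxy)phenyl]propan-1-ol
Product: 20 [(1R,2S,3S)-2-(benzyloxy)-1-[4-(benzyloxy)phenyl]-3-ArD-3-[4-(prop-2-en-1-yloxy)phenyl]propoxy]triethylsilane
Conditions: Et3SiOTf, 2,6-lutidine, CH2Cl2, −78 → 0 °C
Reagents that add atoms: triethylsilyl trifluoromethanesulfonate, CC[Si](CC)(CC)OS(=O)(=O)C(F)(F)F
Why: Silylation of a hindered secondary alcohol with a silyl triflate and a hindered pyridine base.

Step 14
Reactants: 20 [(1R,2S,3S)-2-(benzyloxy)-1-[4-(benzyloxy)phenyl]-3-ArD-3-[4-(prop-2-en-1-yloxy)phenyl]propoxy]triethylsilane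
Product: 21 4-[(1S,2S,3R)-2-(benzyloxy)-3-[4-(benzyloxy)phenyl]-1-ArD-3-[(triethylsilyl)oxy]propyl]phenol
Conditions: Pd(PPh3)4 (5 mol %), morpholine, THF, rt
Reagents that add atoms: none
Why: Tsuji–Trost deallylation; zerovalent palladium ionises the aryl allyl ether to an allylpalladium phenoxide and morpholine takes up the allyl group, while benzyl ethers, the silyl ether and the stilbene are inert.

Step 15
Reactants: 21 4-[(1S,2S,3R)-2-(benzyloxy)-3-[4-(benzyloxy)phenyl]-1-ArD-3-[(triethylsilyl)oxy]propyl]phenol
Product: 22 4-[(1S,2S,3R)-2-(benzyloxy)-3-[4-(benzyloxy)phenyl]-1-ArD-3-[(triethylsilyl)oxy]propyl]-4-methoxycyclohexa-2,5-dien-1-one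
Conditions: PhI(OAc)2 (1.1 equiv), NaHCO3, MeOH/CH2Cl2 (3:1), 0 °C
Reagents that add atoms: methanol, CO
Why: Oxidative dearomatisation of a para-alkylphenol by a trivalent iodine reagent; solvent methanol attacks the para carbon C4a and gives the para-quinol methyl ether. The silyl ether on the C2 oxygen prevents spirocyclisation onto C4a, and C4a is not a stereocentre because its two vinyl arms are identical.

Step 16
Reactants: 22 4-[(1S,2S,3R)-2-(benzyloxy)-3-[4-(benzyloxy)phenyl]-1-ArD-3-[(triethylsilyl)oxy]propyl]-4-methoxycyclohexa-2,5-dien-1-one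
Product: 25 (2R,3S,4S)-3-(benzyloxy)-2-[4-(benzyloxy)phenyl]-4-ArD-3,4-dihydro-2H-chromen-7-ol, via free C2 alcohol 23 (not isolated), via cis-fused methoxy enone 24 (not isolated)
Conditions: TsOH·H2O (1.5 equiv), CH2Cl2/MeCN (1:1), 0 °C → rt
Reagents that add atoms: none
Why: The acid and its water of hydration hydrolyse the triethylsilyl ether and give alcohol 23. The C2 hydroxyl then adds to the acid-activated dienone at the β-carbon C8a (or at the diastereotopic C5, which leads to the same flavan) in a 6-exo-trig oxa-Michael addition; this forms O1–C8a and closes the pyran ring as the cis-fused enone 24. Enolisation of 24 towards C8 gives a 4a-methoxy-4a,8a-dihydroarene, which ionises at C4a and loses the C8a proton, so that methanol leaves as water leaves an arene hydrate and ring A returns as the phenol of 25. The closest known reaction type is the dearomatisation, hetero-Michael addition and rearomatisation sequence of 4-alkyl-4-methoxycyclohexa-2,5-dienones that carry a tethered oxygen or nitrogen nucleophile. No stereocentre is made, because C4a and C8a end up sp2, and C2, C3 and C4 are untouched, because the C2–O bond is kept and only the group on that oxygen changes. The step needs the C2 oxygen to react and not the C3 oxygen, which the benzyl ether on C3 secures, and it needs ring closure to outrun acid-induced loss of the side chain from C4a or a 1,2-shift, which the intramolecular six-membered transition state and the low temperature favour.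

Step 17
Reactants: 25 (2R,3S,4S)-3-(benzyloxy)-2-[4-(benzyloxy)phenyl]-4-ArD-3,4-dihydro-2H-chromen-7-ol
Product: 26 (2R,3S,4S)-4-[2-[(E)-2-(3,4-dihydroxyphenyl)ethenyl]-4,6-dihydroxyphenyl]-2-(4-hydroxyphenyl)-3,4-dihydro-2H-chromene-3,7-diol
Conditions: BCl3 (excess), C6HMe5, CH2Cl2, −78 → −30 °C; then MeOH
Reagents that add atoms: none
Why: Lewis acid debenzylation with a cation scavenger; BCl3 activates each ether oxygen and pentamethylbenzene takes up the benzyl cations by Friedel–Crafts alkylation, so the stilbene and the electron-rich rings are not benzylated and no hydrogenation is needed. Only O–CH2Ph bonds are broken, so the three stereocentres are kept.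

## Compound list

1 | 3,5-bis(benzyloxy)benzaldehyde | O=Cc1cc(OCc2ccccc2)cc(OCc2ccccc2)c1 | starting material
2 | 3,5-bis(benzyloxy)-2-bromobenzaldehyde | O=Cc1cc(OCc2ccccc2)cc(OCc2ccccc2)c1Br | intermediate
3 | 4-(chloromethyl)-1,2-bis(benzyloxy)benzene | ClCc1ccc(OCc2ccccc2)c(OCc2ccccc2)c1 | starting material
4 | diethyl [3,4-bis(benzyloxy)benzyl]phosphonate | CCOP(=O)(OCC)Cc1ccc(OCc2ccccc2)c(OCc2ccccc2)c1 | intermediate
5 | 1,5-bis(benzyloxy)-3-[(E)-2-[3,4-bis(benzyloxy)phenyl]ethenyl]-2-bromobenzene | Brc1c(OCc2ccccc2)cc(OCc2ccccc2)cc1/C=C/c1ccc(OCc2ccccc2)c(OCc2ccccc2)c1 | intermediate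
6 | (2E)-3-(4,4,5,5-tetramethyl-1,3,2-dioxaborolan-2-yl)prop-2-en-1-ol | OC/C=C/B1OC(C)(C)C(C)(C)O1 | starting material
7 | (2E)-3-[2,4-bis(benzyloxy)-6-[(E)-2-[3,4-bis(benzyloxy)phenyl]ethenyl]phenyl]prop-2-en-1-ol | OC/C=C/c1c(OCc2ccccc2)cc(OCc2ccccc2)cc1/C=C/c1ccc(OCc2ccccc2)c(OCc2ccccc2)c1 | intermediate
8 | [(2R,3R)-3-ArD-oxiran-2-yl]methanol | OC[C@H]1O[C@@H]1c1c(OCc2ccccc2)cc(OCc2ccccc2)cc1/C=C/c1ccc(OCc2ccccc2)c(OCc2ccccc2)c1 | intermediate
9 | 1-bromo-4-(prop-2-en-1-yloxy)benzene | C=CCOc1ccc(Br)cc1 | starting material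
10 | 4-(prop-2-en-1-yloxy)phenylmagnesium bromide | C=CCOc1ccc([Mg]Br)cc1 | intermediate
11 | (2S,3S)-3-ArD-3-[4-(prop-2-en-1-yloxy)phenyl]propane-1,2-diol | C=CCOc1ccc(cc1)[C@@H](c1c(OCc2ccccc2)cc(OCc2ccccc2)cc1/C=C/c1ccc(OCc2ccccc2)c(OCc2ccccc2)c1)[C@H](O)CO | intermediate
12 | (4S)-4-[(S)-ArD[4-(prop-2-en-1-yloxy)phenyl]methyl]-2-phenyl-1,3-dioxolane (both epimers at the acetal carbon) | C=CCOc1ccc(cc1)[C@@H](c1c(OCc2ccccc2)cc(OCc2ccccc2)cc1/C=C/c1ccc(OCc2ccccc2)c(OCc2ccccc2)c1)[C@H]1COC(c2ccccc2)O1 | intermediate
13 | (2S,3S)-2-(benzyloxy)-3-ArD-3-[4-(prop-2-en-1-yloxy)phenyl]propan-1-ol | C=CCOc1ccc(cc1)[C@@H](c1c(OCc2ccccc2)cc(OCc2ccccc2)cc1/C=C/c1ccc(OCc2ccccc2)c(OCc2ccccc2)c1)[C@H](OCc1ccccc1)CO | intermediate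
14 | (2S,3S)-2-(benzyloxy)-3-ArD-3-[4-(prop-2-en-1-yloxy)phenyl]propanal | C=CCOc1ccc(cc1)[C@@H](c1c(OCc2ccccc2)cc(OCc2ccccc2)cc1/C=C/c1ccc(OCc2ccccc2)c(OCc2ccccc2)c1)[C@H](OCc1ccccc1)C=O | intermediate
15 | 1-(benzyloxy)-4-bromobenzene | Brc1ccc(OCc2ccccc2)cc1 | starting material
16 | 4-(benzyloxy)phenylmagnesium bromide | Br[Mg]c1ccc(OCc2ccccc2)cc1 | intermediate
17 | (2S,3S)-2-(benzyloxy)-1-[4-(benzyloxy)phenyl]-3-ArD-3-[4-(prop-2-en-1-yloxy)phenyl]propan-1-ol (both C1 epimers) | C=CCOc1ccc(cc1)[C@@H](c1c(OCc2ccccc2)cc(OCc2ccccc2)cc1/C=C/c1ccc(OCc2ccccc2)c(OCc2ccccc2)c1)[C@H](OCc1ccccc1)C(O)c1ccc(OCc2ccccc2)cc1 | intermediate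
18 | (2S,3S)-2-(benzyloxy)-1-[4-(benzyloxy)phenyl]-3-ArD-3-[4-(prop-2-en-1-yloxy)phenyl]propan-1-one | C=CCOc1ccc(cc1)[C@@H](c1c(OCc2ccccc2)cc(OCc2ccccc2)cc1/C=C/c1ccc(OCc2ccccc2)c(OCc2ccccc2)c1)[C@H](OCc1ccccc1)C(=O)c1ccc(OCc2ccccc2)cc1 | intermediate
19 | (1R,2S,3S)-2-(benzyloxy)-1-[4-(benzyloxy)phenyl]-3-ArD-3-[4-(prop-2-en-1-yloxy)phenyl]propan-1-ol | C=CCOc1ccc(cc1)[C@@H](c1c(OCc2ccccc2)cc(OCc2ccccc2)cc1/C=C/c1ccc(OCc2ccccc2)c(OCc2ccccc2)c1)[C@H](OCc1ccccc1)[C@H](O)c1ccc(OCc2ccccc2)cc1 | intermediate
20 | [(1R,2S,3S)-2-(benzyloxy)-1-[4-(benzyloxy)phenyl]-3-ArD-3-[4-(prop-2-en-1-yloxy)phenyl]propoxy]triethylsilane | C=CCOc1ccc(cc1)[C@@H](c1c(OCc2ccccc2)cc(OCc2ccccc2)cc1/C=C/c1ccc(OCc2ccccc2)c(OCc2ccccc2)c1)[C@H](OCc1ccccc1)[C@H](O[Si](CC)(CC)CC)c1ccc(OCc2ccccc2)cc1 | intermediate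
21 | 4-[(1S,2S,3R)-2-(benzyloxy)-3-[4-(benzyloxy)phenyl]-1-ArD-3-[(triethylsilyl)oxy]propyl]phenol | Oc1ccc(cc1)[C@@H](c1c(OCc2ccccc2)cc(OCc2ccccc2)cc1/C=C/c1ccc(OCc2ccccc2)c(OCc2ccccc2)c1)[C@H](OCc1ccccc1)[C@H](O[Si](CC)(CC)CC)c1ccc(OCc2ccccc2)cc1 | intermediate
22 | 4-[(1S,2S,3R)-2-(benzyloxy)-3-[4-(benzyloxy)phenyl]-1-ArD-3-[(triethylsilyl)oxy]propyl]-4-methoxycyclohexa-2,5-dien-1-one | COC1(C=CC(=O)C=C1)[C@@H](c1c(OCc2ccccc2)cc(OCc2ccccc2)cc1/C=C/c1ccc(OCc2ccccc2)c(OCc2ccccc2)c1)[C@H](OCc1ccccc1)[C@H](O[Si](CC)(CC)CC)c1ccc(OCc2ccccc2)cc1 | intermediate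
23 | 4-[(1S,2S,3R)-2-(benzyloxy)-3-[4-(benzyloxy)phenyl]-3-hydroxy-1-ArD-propyl]-4-methoxycyclohexa-2,5-dien-1-one | COC1(C=CC(=O)C=C1)[C@@H](c1c(OCc2ccccc2)cc(OCc2ccccc2)cc1/C=C/c1ccc(OCc2ccccc2)c(OCc2ccccc2)c1)[C@H](OCc1ccccc1)[C@H](O)c1ccc(OCc2ccccc2)cc1 | intermediate
24 | (2R,3S,4S)-3-(benzyloxy)-2-[4-(benzyloxy)phenyl]-4-ArD-4a-methoxy-2,3,4,4a,8,8a-hexahydro-7H-chromen-7-one (cis ring fusion, either C4a/C8a pair) | c1ccccc1COc1ccc(cc1)[C@H]1OC2CC(=O)C=CC2(OC)[C@@H](c2c(OCc3ccccc3)cc(OCc3ccccc3)cc2/C=C/c2ccc(OCc3ccccc3)c(OCc3ccccc3)c2)[C@@H]1OCc1ccccc1 | intermediate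
25 | (2R,3S,4S)-3-(benzyloxy)-2-[4-(benzyloxy)phenyl]-4-ArD-3,4-dihydro-2H-chromen-7-ol | c1ccccc1COc1ccc(cc1)[C@H]1Oc2cc(O)ccc2[C@@H](c2c(OCc3ccccc3)cc(OCc3ccccc3)cc2/C=C/c2ccc(OCc3ccccc3)c(OCc3ccccc3)c2)[C@@H]1OCc1ccccc1 | intermediate
26 | (2R,3S,4S)-4-[2-[(E)-2-(3,4-dihydroxyphenyl)ethenyl]-4,6-dihydroxyphenyl]-2-(4-hydroxyphenyl)-3,4-dihydro-2H-chromene-3,7-diol | Oc1ccc([C@H]2Oc3cc(O)ccc3[C@@H](c3c(O)cc(O)cc3/C=C/c3ccc(O)c(O)c3)[C@@H]2O)cc1 | target

## Step count and least certain steps

Total step count: 17. Longest linear sequence: 16 steps (from 1 through steps 1 and 3 to 17; the branch from 3 through steps 2 and 3 to 17 is equally long).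

**Step 16 (key step).**
- What may go wrong: the cross-conjugated dienone meets acid before the C2 hydroxyl is free. The protonated dienone can shed the whole C4 side chain as a benzylic cation stabilised by ring D (a fragmentation that restores an aromatic ring), or it can undergo a 1,2-shift of the dienone–phenol type. It can also be attacked at C5 or C8a by water, or by the C3 benzyloxy oxygen with loss of the benzyl group and closure of a five-membered ring.
- Fallback: the three events are separated and the polarity of the ring closure is reversed, so that the dienone never meets acid. It sets out from 22. Bu4NF buffered with AcOH in THF removes the silyl group and gives alcohol 23. A catalytic amount of KOt-Bu in THF closes the ring by conjugate addition of the alkoxide to the neutral dienone, and enone 24 is isolated. PPTS in CH2Cl2 then expels methanol from 24, which can no longer fragment to a phenol, and the route is rejoined at 25. Both intermediates are already in the compound list (no new compound; F0).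

**Step 6 (together with the isolation of its substrate 8 from step 5).**
- What may go wrong: the benzylic C–O bond of the epoxide is activated by the ortho and para benzyloxy groups of ring D. Titanium or magnesium Lewis acids can ionise it, which leads to rearrangement to carbonyl compounds, to opening by halide followed by substitution with overall retention, or to loss of configuration at the future C4. Attack at the non-benzylic carbon is a further risk.
- Fallback: the epoxide is by-passed and the two centres are made in the other order by catalyst control. It sets out from 7. MnO2 in CH2Cl2 gives (2E)-3-ArD-prop-2-enal F1. Rhodium-catalysed asymmetric conjugate addition of 4-(prop-2-en-1-yloxy)phenylboronic acid (Rh(acac)(C2H4)2, a chiral diene ligand of the enantiomer that gives the (3S) product, KOH, dioxane/H2O) gives (3S)-3-ArD-3-[4-(prop-2-en-1-yloxy)phenyl]propanal F2. D-Proline-catalysed α-aminoxylation with nitrosobenzene, with NaBH4 reduction in the same flask, gives (2S,3S)-3-ArD-2-[(phenylamino)oxy]-3-[4-(prop-2-en-1-yloxy)phenyl]propan-1-ol F3. Zn in AcOH cleaves the N–O bond, and the route is rejoined at diol 11.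

**Step 15.**
- What may go wrong: the oxidised phenol can lose the doubly benzylic C4 proton and form a para-quinone methide, which erases C4, in competition with methanol capture at C4a. The ortho-styryl alkene of ring D can capture the electrophilic ring A. Acetic acid can remove the silyl group, which would be followed by spirocyclisation.
- Fallback: the phenol is oxygenated without a cationic intermediate. It sets out from 21. KHSO5 (used as 2KHSO5·KHSO4·K2SO4) with NaHCO3 in MeCN/H2O generates singlet oxygen, which should add to the para position and give 4-[(1S,2S,3R)-2-(benzyloxy)-3-[4-(benzyloxy)phenyl]-1-ArD-3-[(triethylsilyl)oxy]propyl]-4-hydroperoxycyclohexa-2,5-dien-1-one F4. Me2S reduces it to the para-quinol 4-[(1S,2S,3R)-2-(benzyloxy)-3-[4-(benzyloxy)phenyl]-1-ArD-3-[(triethylsilyl)oxy]propyl]-4-hydroxycyclohexa-2,5-dien-1-one F5. Under the conditions of step 16, F5 should lose the silyl group, cyclise and lose water instead of methanol, and the route is rejoined at 25.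

**Step 17.**
- What may go wrong: the Lewis acid can ionise the C2–O1 bond, with epimerisation at C2, or trigger cyclisation of the stilbene onto a neighbouring electron-rich ring. The secondary alkyl benzyl ether on the C3 oxygen may be cleaved incompletely. The free polyphenol may oxidise during isolation.
- Fallback: the cleavage is changed from cation transfer to nucleophile-assisted dealkylation, and the product is isolated as an ester. It sets out from 25. AlCl3 with N,N-dimethylaniline in CH2Cl2 removes the benzyl groups, and the crude polyphenol is acetylated at once (Ac2O, pyridine) to the chromatographable heptaacetate (2R,3S,4S)-3-acetoxy-2-(4-acetoxyphenyl)-4-[2,4-diacetoxy-6-[(E)-2-(3,4-diacetoxyphenyl)ethenyl]phenyl]-3,4-dihydro-2H-chromen-7-yl acetate F6. Degassed K2CO3 in MeOH at 0 °C releases 26.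

**Step 8.**
- What may go wrong: poor regioselectivity in the reductive acetal opening, which would put the benzyl group on the primary oxygen and lead to the wrong aldehyde.
- Fallback: the two oxygens are told apart by stepwise protection, without the acetal. It sets out from diol 11. t-BuMe2SiCl and imidazole silylate the primary hydroxyl and give (2S,3S)-1-[(tert-butyldimethylsilyl)oxy]-3-ArD-3-[4-(prop-2-en-1-yloxy)phenyl]propan-2-ol F7. NaH and benzyl bromide give [(2S,3S)-2-(benzyloxy)-3-ArD-3-[4-(prop-2-en-1-yloxy)phenyl]propoxy](tert-butyl)dimethylsilane F8. Bu4NF frees the primary alcohol, and the route is rejoined at 13.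

## Further compounds

F0 | step 16 | none | none
F1 | step 6 | (2E)-3-ArD-prop-2-enal | O=C/C=C/c1c(OCc2ccccc2)cc(OCc2ccccc2)cc1/C=C/c1ccc(OCc2ccccc2)c(OCc2ccccc2)c1
F2 | step 6 | (3S)-3-ArD-3-[4-(prop-2-en-1-yloxy)phenyl]propanal | C=CCOc1ccc(cc1)[C@@H](c1c(OCc2ccccc2)cc(OCc2ccccc2)cc1/C=C/c1ccc(OCc2ccccc2)c(OCc2ccccc2)c1)CC=O
F3 | step 6 | (2S,3S)-3-ArD-2-[(phenylamino)oxy]-3-[4-(prop-2-en-1-yloxy)phenyl]propan-1-ol | C=CCOc1ccc(cc1)[C@@H](c1c(OCc2ccccc2)cc(OCc2ccccc2)cc1/C=C/c1ccc(OCc2ccccc2)c(OCc2ccccc2)c1)[C@H](ONc1ccccc1)CO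
F4 | step 15 | 4-[(1S,2S,3R)-2-(benzyloxy)-3-[4-(benzyloxy)phenyl]-1-ArD-3-[(triethylsilyl)oxy]propyl]-4-hydroperoxycyclohexa-2,5-dien-1-one | OOC1(C=CC(=O)C=C1)[C@@H](c1c(OCc2ccccc2)cc(OCc2ccccc2)cc1/C=C/c1ccc(OCc2ccccc2)c(OCc2ccccc2)c1)[C@H](OCc1ccccc1)[C@H](O[Si](CC)(CC)CC)c1ccc(OCc2ccccc2)cc1
F5 | step 15 | 4-[(1S,2S,3R)-2-(benzyloxy)-3-[4-(benzyloxy)phenyl]-1-ArD-3-[(triethylsilyl)oxy]propyl]-4-hydroxycyclohexa-2,5-dien-1-one | OC1(C=CC(=O)C=C1)[C@@H](c1c(OCc2ccccc2)cc(OCc2ccccc2)cc1/C=C/c1ccc(OCc2ccccc2)c(OCc2ccccc2)c1)[C@H](OCc1ccccc1)[C@H](O[Si](CC)(CC)CC)c1ccc(OCc2ccccc2)cc1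
F6 | step 17 | (2R,3S,4S)-3-acetoxy-2-(4-acetoxyphenyl)-4-[2,4-diacetoxy-6-[(E)-2-(3,4-diacetoxyphenyl)ethenyl]phenyl]-3,4-dihydro-2H-chromen-7-yl acetate | CC(=O)Oc1ccc([C@H]2Oc3cc(OC(C)=O)ccc3[C@@H](c3c(OC(C)=O)cc(OC(C)=O)cc3/C=C/c3ccc(OC(C)=O)c(OC(C)=O)c3)[C@@H]2OC(C)=O)cc1
F7 | step 8 | (2S,3S)-1-[(tert-butyldimethylsilyl)oxy]-3-ArD-3-[4-(prop-2-en-1-yloxy)phenyl]propan-2-ol | C=CCOc1ccc(cc1)[C@@H](c1c(OCc2ccccc2)cc(OCc2ccccc2)cc1/C=C/c1ccc(OCc2ccccc2)c(OCc2ccccc2)c1)[C@H](O)CO[Si](C)(C)C(C)(C)C
F8 | step 8 | [(2S,3S)-2-(benzyloxy)-3-ArD-3-[4-(prop-2-en-1-yloxy)phenyl]propoxy](tert-butyl)dimethylsilane | C=CCOc1ccc(cc1)[C@@H](c1c(OCc2ccccc2)cc(OCc2ccccc2)cc1/C=C/c1ccc(OCc2ccccc2)c(OCc2ccccc2)c1)[C@H](OCc1ccccc1)CO[Si](C)(C)C(C)(C)C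
A1 | alternative 1 | 4-(benzyloxy)-2-[[(1S)-1-[4-(benzyloxy)phenyl]prop-2-en-1-yl]oxy]-1-[1-[2,4-bis(benzyloxy)-6-bromophenyl]ethenyl]benzene | c1ccccc1COc1ccc(cc1)[C@H](C=C)Oc1cc(OCc2ccccc2)ccc1C(=C)c1c(OCc2ccccc2)cc(OCc2ccccc2)cc1Br
A2 | alternative 1 | (2S)-7-(benzyloxy)-2-[4-(benzyloxy)phenyl]-4-[2,4-bis(benzyloxy)-6-bromophenyl]-2H-chromene | c1ccccc1COc1ccc(cc1)[C@H]1Oc2cc(OCc3ccccc3)ccc2C(c2c(OCc3ccccc3)cc(OCc3ccccc3)cc2Br)=C1
A3 | alternative 2 | [4-(benzyloxy)-2-hydroxyphenyl][2,4-bis(benzyloxy)-6-bromophenyl]methanol (racemic) | OC(c1ccc(OCc2ccccc2)cc1O)c1c(OCc2ccccc2)cc(OCc2ccccc2)cc1Br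
A4 | alternative 2 | 2-[(E)-2-[4-(benzyloxy)phenyl]ethenyl]-4,4,5,5-tetramethyl-1,3,2-dioxaborolane | c1ccccc1COc1ccc(cc1)/C=C/B1OC(C)(C)C(C)(C)O1
A5 | alternative 2 | 2-[(2S,3S,4S)-7-(benzyloxy)-2-[4-(benzyloxy)phenyl]-4-[2,4-bis(benzyloxy)-6-bromophenyl]-3,4-dihydro-2H-chromen-3-yl]-4,4,5,5-tetramethyl-1,3,2-dioxaborolane (2,3-trans-3,4-trans) | c1ccccc1COc1ccc(cc1)[C@H]1Oc2cc(OCc3ccccc3)ccc2[C@@H](c2c(OCc3ccccc3)cc(OCc3ccccc3)cc2Br)[C@@H]1B1OC(C)(C)C(C)(C)O1
A6 | alternative 3 | 4-[(2R,3S,4R)-3,7-bis(benzyloxy)-2-[4-(benzyloxy)phenyl]-3,4-dihydro-2H-chromen-4-yl]-3-[(E)-2-[3,4-bis(benzyloxy)phenyl]ethenyl]cyclobut-2-en-1-one (ring carbon C4 of the cyclobutenone unspecified) | c1ccccc1COc1ccc(cc1)[C@H]1Oc2cc(OCc3ccccc3)ccc2[C@@H](C2C(=O)C=C2/C=C/c2ccc(OCc3ccccc3)c(OCc3ccccc3)c2)[C@@H]1OCc1ccccc1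
A7 | alternative 3 | (ethynyloxy)tri(propan-2-yl)silane | C#CO[Si](C(C)C)(C(C)C)C(C)C
A8 | alternative 3 | 2-[(2R,3S,4S)-3,7-bis(benzyloxy)-2-[4-(benzyloxy)phenyl]-3,4-dihydro-2H-chromen-4-yl]-3-[(E)-2-[3,4-bis(benzyloxy)phenyl]ethenyl]-5-[tri(propan-2-yl)silyloxy]phenol | c1ccccc1COc1ccc(cc1)[C@H]1Oc2cc(OCc3ccccc3)ccc2[C@@H](c2c(O)cc(O[Si](C(C)C)(C(C)C)C(C)C)cc2/C=C/c2ccc(OCc3ccccc3)c(OCc3ccccc3)c2)[C@@H]1OCc1ccccc1
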